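The ketone bond from ring A carbon C1 to the side-chain carbonyl is disconnected, with ring A carried as a cyclohexane-1,3-dione. The oxygens on C2 and C4 are the dione carbonyls, C3 is the dione C2, and C1 (acyl) and C5 (prenyl) are its two γ-carbons. The dianion of 4-prenylcyclohexane-1,3-dione, nucleophilic at its open γ-CH2, is acylated by an (S)-α-silyloxy Weinreb amide made from O-methyl-L-tyrosine. This joins both halves in one operation and leaves the stereocentre untouched. Silylation, dehydrogenation and buffered fluoride then reveal the resorcinol.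

Key step: step 6

Remark: the ring stereocentres of the non-aromatic ring A intermediates are left undefined (racemic or epimeric mixtures) because aromatisation removes them; only the side-chain centre is carried as a single configuration.

Step 1
Reactants: 1 3-ethoxycyclohex-2-en-1-one; 2 prenyl bromide (1-bromo-3-methylbut-2-ene)
Product: 4 3-ethoxy-6-(3-methylbut-2-en-1-yl)cyclohex-2-en-1-one (racemic), via lithium dienolate 3 (not isolated)
Conditions: LiN(iPr)2 (1.1 equiv), THF, −78 °C; then 2, −78 °C → rt
Reagents that add atoms: none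
Why: Stork–Danheiser kinetic alkylation: the amide base removes the α′ proton next to the carbonyl of the vinylogous ester, and the cross-conjugated enolate is alkylated at that carbon by the reactive allylic bromide (SN2); the new ring centre is racemic and is aromatised later.

Step 2
Reactants: 4 3-ethoxy-6-(3-methylbut-2-en-1-yl)cyclohex-2-en-1-one
Product: 5 4-(3-methylbut-2-en-1-yl)cyclohexane-1,3-dione (racemic, largely enolised)
Conditions: 1 M HCl aq, THF, rt
Reagents that add atoms: water, O
Why: Acid-catalysed hydrolysis of the vinylogous ester (enol ether) releases the 1,3-dione with the prenyl group on a γ-carbon; dilute acid at room temperature should leave the trisubstituted alkene untouched.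

Step 3
Reactants: 6 O-methyl-L-tyrosine
Product: 8 (2S)-2-hydroxy-3-(4-methoxyphenyl)propanoic acid, via alpha-lactone 7 (not isolated)
Conditions: NaNO2, 1 M H2SO4 aq, 0 °C → rt
Reagents that add atoms: water, O
Why: Diazotisation of an α-amino acid with carboxylate participation: the carboxylate displaces N2 with inversion to give the (R)-α-lactone, which water opens at Cα with a second inversion, so the (S) configuration of the amino acid is retained overall.

Step 4
Reactants: 8 (2S)-2-hydroxy-3-(4-methoxyphenyl)propanoic acid
Product: 9 (2S)-2-hydroxy-N-methoxy-3-(4-methoxyphenyl)-N-methylpropanamide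
Conditions: MeNHOMe·HCl, EDC·HCl, HOBt, N-methylmorpholine, CH2Cl2, 0 °C → rt
Reagents that add atoms: N,O-dimethylhydroxylamine hydrochloride, CNOC.Cl
Why: Carbodiimide/HOBt amide coupling (Weinreb amide formation); the amine outcompetes the free secondary hydroxyl for the active ester, and an α-hydroxy acid has no oxazolone pathway, so the stereocentre should be preserved.

Step 5
Reactants: 9 (2S)-2-hydroxy-N-methoxy-3-(4-methoxyphenyl)-N-methylpropanamide
Product: 10 (2S)-2-(tert-butyldimethylsilyloxy)-N-methoxy-3-(4-methoxyphenyl)-N-methylpropanamide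
Conditions: TBSCl, imidazole, DMF, rt
Reagents that add atoms: tert-butyldimethylsilyl chloride (TBSCl), CC(C)(C)[Si](C)(C)Cl
Why: Corey silylation of a secondary alcohol; the silyl ether removes the only acidic O–H from the electrophile and is cleaved at the end together with the aryl silyl ethers.

Step 6
Reactants: 5 4-(3-methylbut-2-en-1-yl)cyclohexane-1,3-dione; 10 (2S)-2-(tert-butyldimethylsilyloxy)-N-methoxy-3-(4-methoxyphenyl)-N-methylpropanamide
Product: 13 4-[(2S)-2-(tert-butyldimethylsilyloxy)-3-(4-methoxyphenyl)propanoyl]-6-(3-methylbut-2-en-1-yl)cyclohexane-1,3-dione (mixture of ring epimers), via dilithium dianion 11 (not isolated), via tetrahedral dilithium adduct 12 (not isolated)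
Conditions: 5 (2.0 equiv), LiN(iPr)2 (4.0 equiv), THF/DMPU, −78 → 0 °C; then 10 (1.0 equiv), −78 → −20 °C; 1 M HCl to pH 3–4
Reagents that add atoms: none
Why: The first equivalent of base gives the delocalised dione enolate and the second removes a proton from the unhindered ring CH2 beside the carbonyl remote from the prenyl group, so dianion 11 carries a localised terminal carbanion that adds to the amide carbonyl of 10; the lithium chelate 12 holds the tetrahedral stage until the acidic quench, which should prevent over-addition and keep the side-chain centre from enolising. The closest known reactions are the terminal (γ) acylation of β-diketone dianions, the γ-alkylation of cyclohexane-1,3-dione dianions and the Weinreb ketone synthesis. No ring is closed. No lasting stereocentre is created: the (S) centre comes unchanged from 10, while the two ring centres are epimeric, enolised towards the ring and later aromatised. The selectivity required is site selectivity among the ring carbons (open γ-CH2 against the prenyl-bearing CH and the central carbon); it is secured by kinetic deprotonation at the less substituted γ-position and by the far higher nucleophilicity of the terminal carbanion compared with the stabilised central enolate carbon. The cheap dione is used in excess with exactly two equivalents of base per dione, so that no free amide base meets the α-proton of 10.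

Step 7
Reactants: 13 4-[(2S)-2-(tert-butyldimethylsilyloxy)-3-(4-methoxyphenyl)propanoyl]-6-(3-methylbut-2-en-1-yl)cyclohexane-1,3-dione
Product: 14 (2S)-1-[2,4-bis(tert-butyldimethylsilyloxy)-5-(3-methylbut-2-en-1-yl)cyclohexa-1,3-dien-1-yl]-2-(tert-butyldimethylsilyloxy)-3-(4-methoxyphenyl)propan-1-one (ring centre unassigned)
Conditions: TBSOTf (2.2 equiv), 2,6-lutidine (3 equiv), CH2Cl2, −78 → 0 °C
Reagents that add atoms: tert-butyldimethylsilyl trifluoromethanesulfonate (TBSOTf), CC(C)(C)[Si](C)(C)OS(=O)(=O)C(F)(F)F
Why: O-silylation of the two enolised β-dicarbonyl units (silyl enol ether formation with a silyl triflate and a weak amine base) should give the conjugated bis-silyl dienol ether; 2,6-lutidine silylates enolic O–H but is too weak to enolise the side-chain ketone towards Cα, and an isomer silylated on the side-chain carbonyl oxygen would converge on the same arene in step 8.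

Step 8
Reactants: 14 (2S)-1-[2,4-bis(tert-butyldimethylsilyloxy)-5-(3-methylbut-2-en-1-yl)cyclohexa-1,3-dien-1-yl]-2-(tert-butyldimethylsilyloxy)-3-(4-methoxyphenyl)propan-1-one
Product: 15 (2S)-1-[2,4-bis(tert-butyldimethylsilyloxy)-5-(3-methylbut-2-en-1-yl)phenyl]-2-(tert-butyldimethylsilyloxy)-3-(4-methoxyphenyl)propan-1-one
Conditions: DDQ (1.05 equiv), 2,4,6-collidine (cat.), PhMe, 0 °C → rt
Reagents that add atoms: none
Why: DDQ dehydrogenation of a silyloxy cyclohexadiene: hydride is abstracted from the ring CH2 allylic to the silyl enol ether to give a doubly oxygen-stabilised pentadienyl cation, which loses the neighbouring ring proton to form the arene with both oxygens still silylated, so no free ortho-prenyl phenol meets the oxidant and the electron-rich dienol ether should react well before the prenyl or anisyl C–H bonds.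

Step 9
Reactants: 15 (2S)-1-[2,4-bis(tert-butyldimethylsilyloxy)-5-(3-methylbut-2-en-1-yl)phenyl]-2-(tert-butyldimethylsilyloxy)-3-(4-methoxyphenyl)propan-1-one
Product: 16 Lespeflorin C2, (2S)-1-[2,4-dihydroxy-5-(3-methylbut-2-en-1-yl)phenyl]-2-hydroxy-3-(4-methoxyphenyl)propan-1-one
Conditions: Bu4NF (3.5 equiv), AcOH (3.5 equiv), THF, 0 °C → rt
Reagents that add atoms: none
Why: Fluoride-mediated cleavage of the two aryl and one alkyl silyl ethers, driven by Si–F bond formation; the acetic acid buffer should suppress base-induced epimerisation or ketol shift of the α-hydroxy ketone, and no acid strong enough to cyclise the ortho-prenyl phenol to a chroman is present.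

Compound list
1 | 3-ethoxycyclohex-2-en-1-one | CCOC1=CC(=O)CCC1 | starting material
2 | prenyl bromide (1-bromo-3-methylbut-2-ene) | CC(C)=CCBr | starting material
3 | lithium 5-ethoxycyclohexa-1,5-dien-1-olate (kinetic enolate of 1, not isolated) | CCOC1=CC([O-])=CCC1.[Li+] | intermediate
4 | 3-ethoxy-6-(3-methylbut-2-en-1-yl)cyclohex-2-en-1-one (racemic) | CCOC1=CC(=O)C(CC=C(C)C)CC1 | intermediate
5 | 4-(3-methylbut-2-en-1-yl)cyclohexane-1,3-dione (racemic) | CC(C)=CCC1CCC(=O)CC1=O | intermediate
6 | O-methyl-L-tyrosine, (2S)-2-amino-3-(4-methoxyphenyl)propanoic acid | COc1ccc(C[C@H](N)C(=O)O)cc1 | starting material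
7 | (3R)-3-(4-methoxybenzyl)oxiran-2-one (α-lactone, not isolated) | COc1ccc(C[C@H]2OC2=O)cc1 | intermediate
8 | (2S)-2-hydroxy-3-(4-methoxyphenyl)propanoic acid | COc1ccc(C[C@H](O)C(=O)O)cc1 | intermediate
9 | (2S)-2-hydroxy-N-methoxy-3-(4-methoxyphenyl)-N-methylpropanamide | COc1ccc(C[C@H](O)C(=O)N(C)OC)cc1 | intermediate
10 | (2S)-2-(tert-butyldimethylsilyloxy)-N-methoxy-3-(4-methoxyphenyl)-N-methylpropanamide | COc1ccc(C[C@H](O[Si](C)(C)C(C)(C)C)C(=O)N(C)OC)cc1 | intermediate
11 | dilithium dienediolate (dianion) of 5, carbanion at the unsubstituted γ-carbon (not isolated) | CC(C)=CCC1CC=C([O-])C=C1[O-].[Li+].[Li+] | intermediate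
12 | tetrahedral dilithium adduct of 11 with 10, (S) side chain, other centres unassigned (not isolated) | COc1ccc(C[C@H](O[Si](C)(C)C(C)(C)C)C([O-])(N(C)OC)C2CC(CC=C(C)C)C(=O)C=C2[O-])cc1.[Li+].[Li+] | intermediate
13 | 4-[(2S)-2-(tert-butyldimethylsilyloxy)-3-(4-methoxyphenyl)propanoyl]-6-(3-methylbut-2-en-1-yl)cyclohexane-1,3-dione (ring epimers) | COc1ccc(C[C@H](O[Si](C)(C)C(C)(C)C)C(=O)C2CC(CC=C(C)C)C(=O)CC2=O)cc1 | intermediate
14 | (2S)-1-[2,4-bis(tert-butyldimethylsilyloxy)-5-(3-methylbut-2-en-1-yl)cyclohexa-1,3-dien-1-yl]-2-(tert-butyldimethylsilyloxy)-3-(4-methoxyphenyl)propan-1-one | COc1ccc(C[C@H](O[Si](C)(C)C(C)(C)C)C(=O)C2=C(O[Si](C)(C)C(C)(C)C)C=C(O[Si](C)(C)C(C)(C)C)C(CC=C(C)C)C2)cc1 | intermediate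
15 | (2S)-1-[2,4-bis(tert-butyldimethylsilyloxy)-5-(3-methylbut-2-en-1-yl)phenyl]-2-(tert-butyldimethylsilyloxy)-3-(4-methoxyphenyl)propan-1-one | COc1ccc(C[C@H](O[Si](C)(C)C(C)(C)C)C(=O)c2cc(CC=C(C)C)c(O[Si](C)(C)C(C)(C)C)cc2O[Si](C)(C)C(C)(C)C)cc1 | intermediate
16 | Lespeflorin C2, (2S)-1-[2,4-dihydroxy-5-(3-methylbut-2-en-1-yl)phenyl]-2-hydroxy-3-(4-methoxyphenyl)propan-1-one | COc1ccc(C[C@H](O)C(=O)c2cc(CC=C(C)C)c(O)cc2O)cc1 | target

Total step count: 9. Longest linear sequence: 7 steps (steps 3, 4, 5, 6, 7, 8, 9 from O-methyl-L-tyrosine); the dione branch contributes steps 1 and 2.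

Steps most likely to fail

Step 6. Proton transfer from the α-C–H of the amide to the strongly basic dianion may stall the addition and racemise unreacted amide. Addition to the hindered α-silyloxy amide may also be slow, and some metalation may occur at the prenyl-bearing ring carbon. The fallback sets out from 10 (with 5 as before) and returns at 13. The amide 10 would be reduced with iBu2AlH (THF, −78 °C) to the aldehyde (2S)-2-(tert-butyldimethylsilyloxy)-3-(4-methoxyphenyl)propanal F1. Dianion 11, generated from 5 as in step 6, would be added to F1 at −78 °C in an aldol reaction, which is much faster than proton transfer, to give the hydroxy dione 4-[(2S)-2-(tert-butyldimethylsilyloxy)-1-hydroxy-3-(4-methoxyphenyl)propyl]-6-(3-methylbut-2-en-1-yl)cyclohexane-1,3-dione F2 as a mixture of carbinol epimers. Oxidation of the secondary alcohol with Dess–Martin periodinane (NaHCO3, CH2Cl2, 0 °C) would then give 13.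

Step 8. Hydride abstraction may compete at the anisyl benzylic CH2 or the prenyl allylic positions. The oxidation may stall because the acyl-substituted enol ether is electron-poor, and adventitious loss of a silyl group may open the way to oxidative chromene formation. The fallback sets out from 14 and returns at 16, replacing the quinone by a Saegusa–Ito oxidation. Pd(OAc)2 (1.1 equiv, MeCN, rt) would convert the acyl-substituted silyl enol ether into a carbon-bound enolate of divalent palladium, with loss of the silyl group as its acetate. β-Hydride elimination towards the ring CH2 releases zerovalent palladium and a dienone, which tautomerises to the phenol (2S)-2-(tert-butyldimethylsilyloxy)-1-[4-(tert-butyldimethylsilyloxy)-2-hydroxy-5-(3-methylbut-2-en-1-yl)phenyl]-3-(4-methoxyphenyl)propan-1-one F3. Its free hydroxyl lies next to the ketone and not next to the prenyl group. The buffered fluoride conditions of step 9 would then give 16.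

Step 7. The second silylation may be incomplete, the silyl groups may scramble between oxygens, or over-silylation may enolise the side-chain ketone towards Cα and erode the configuration. The fallback sets out from 13 and returns at 16, using transient trimethylsilyl groups and a one-flask dehydrogenation. Neutral N,O-bis(trimethylsilyl)acetamide (PhMe, rt), which cannot enolise towards Cα, would give the dienol ether (2S)-1-[2,4-bis(trimethylsilyloxy)-5-(3-methylbut-2-en-1-yl)cyclohexa-1,3-dien-1-yl]-2-(tert-butyldimethylsilyloxy)-3-(4-methoxyphenyl)propan-1-one F4. DDQ added to the same flask would give the arene (2S)-1-[2,4-bis(trimethylsilyloxy)-5-(3-methylbut-2-en-1-yl)phenyl]-2-(tert-butyldimethylsilyloxy)-3-(4-methoxyphenyl)propan-1-one F5. A reductive quench (aqueous Na2S2O3) followed by brief methanolysis with a trace of citric acid would hydrolyse the aryl trimethylsilyl ethers to (2S)-2-(tert-butyldimethylsilyloxy)-1-[2,4-dihydroxy-5-(3-methylbut-2-en-1-yl)phenyl]-3-(4-methoxyphenyl)propan-1-one F6. The conditions of step 9 would then remove the remaining silyl ether to give 16.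

Further compounds
F1 | step 6 | (2S)-2-(tert-butyldimethylsilyloxy)-3-(4-methoxyphenyl)propanal | COc1ccc(C[C@H](O[Si](C)(C)C(C)(C)C)C=O)cc1
F2 | step 6 | 4-[(2S)-2-(tert-butyldimethylsilyloxy)-1-hydroxy-3-(4-methoxyphenyl)propyl]-6-(3-methylbut-2-en-1-yl)cyclohexane-1,3-dione | COc1ccc(C[C@H](O[Si](C)(C)C(C)(C)C)C(O)C2CC(CC=C(C)C)C(=O)CC2=O)cc1
F3 | step 8 | (2S)-2-(tert-butyldimethylsilyloxy)-1-[4-(tert-butyldimethylsilyloxy)-2-hydroxy-5-(3-methylbut-2-en-1-yl)phenyl]-3-(4-methoxyphenyl)propan-1-one | COc1ccc(C[C@H](O[Si](C)(C)C(C)(C)C)C(=O)c2cc(CC=C(C)C)c(O[Si](C)(C)C(C)(C)C)cc2O)cc1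
F4 | step 7 | (2S)-1-[2,4-bis(trimethylsilyloxy)-5-(3-methylbut-2-en-1-yl)cyclohexa-1,3-dien-1-yl]-2-(tert-butyldimethylsilyloxy)-3-(4-methoxyphenyl)propan-1-one | COc1ccc(C[C@H](O[Si](C)(C)C(C)(C)C)C(=O)C2=C(O[Si](C)(C)C)C=C(O[Si](C)(C)C)C(CC=C(C)C)C2)cc1
F5 | step 7 | (2S)-1-[2,4-bis(trimethylsilyloxy)-5-(3-methylbut-2-en-1-yl)phenyl]-2-(tert-butyldimethylsilyloxy)-3-(4-methoxyphenyl)propan-1-one | COc1ccc(C[C@H](O[Si](C)(C)C(C)(C)C)C(=O)c2cc(CC=C(C)C)c(O[Si](C)(C)C)cc2O[Si](C)(C)C)cc1
F6 | step 7 | (2S)-2-(tert-butyldimethylsilyloxy)-1-[2,4-dihydroxy-5-(3-methylbut-2-en-1-yl)phenyl]-3-(4-methoxyphenyl)propan-1-one | COc1ccc(C[C@H](O[Si](C)(C)C(C)(C)C)C(=O)c2cc(CC=C(C)C)c(O)cc2O)cc1
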